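**Plan**
- Enabling feature: in ring C the C4 carbonyl is bonded to the C3 methylene, and C2 carries only H, ring B and O1. Ring C is therefore the adduct of a ring A formyl C–H across an O-(1-arylvinyl) ether on the neighbouring ring A oxygen.
- Retrosynthetic cuts, in order: the two MOM ethers; C3–C4 together with C2–H (hydroacylation); the enol ether CH2 and the O1–acyl bond (ester of the ring A phenol with the ring B acid); the C8–CH2 bond (Negishi coupling); the α-carbon–prenyl bond of the side chain.
- Forward order: the lavandulyl chain is made first and joined to resorcinol-derived ring A. Ring A is formylated and its oxygens differentiated, ring B is attached as an ester and methylenated, and ring C closes last before deprotection.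
- Stereochemistry: the side-chain centre comes from an Evans alkylation (auxiliary control) and is not touched again. C2 is set during ring closure by the chiral bisphosphine on rhodium (catalyst control).

Key step: step 17

Remarks on the chemistry:
- The target is (2S) at C2 and (R) at the side-chain centre. The same spatial arrangement is labelled (S) in lavandulol, its iodide, its zinc reagent and the acyl imide, because the CIP priorities change.
- The bisphosphine antipode that leads to the 2S product would be assigned by checking the sense of induction on the first run.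
- Abbreviations: MOM = methoxymethyl; TBS = tert-butyldimethylsilyl; "(R)-lavandulyl" = (2R)-5-methyl-2-(prop-1-en-2-yl)hex-4-en-1-yl.

**Route**

Step 1
Reactants: 1 (S)-4-benzyloxazolidin-2-one; 2 3-methylbut-2-enoyl chloride
Product: 4 (S)-4-benzyl-3-(3-methylbut-2-enoyl)oxazolidin-2-one, via N-lithio oxazolidinone 3 (not isolated)
Conditions: n-BuLi, THF, −78 °C; then 2, −78 → 0 °C
Reagents that add atoms: none
Why: N-acylation of the lithiated Evans oxazolidinone by an acid chloride is a standard imide formation, and the low temperature prevents deconjugation of the enoyl double bond.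

Step 2
Reactants: 4 (S)-4-benzyl-3-(3-methylbut-2-enoyl)oxazolidin-2-one; 5 prenyl bromide (1-bromo-3-methylbut-2-ene)
Product: 7 (S)-4-benzyl-3-[(2S)-5-methyl-2-(prop-1-en-2-yl)hex-4-enoyl]oxazolidin-2-one, via sodium dienolate 6 (not isolated)
Conditions: NaN(SiMe3)2, THF, −78 °C; then 5, −78 → −30 °C
Reagents that add atoms: none
Why: Evans asymmetric alkylation in its deconjugative form: γ-deprotonation of the s-cis enoyl imide gives the sodium-chelated (Z)-dienolate, which prenyl bromide alkylates (SN2) at the α-carbon on the face opposite the benzyl group, setting the (S) centre that becomes the side-chain stereocentre and leaving the double bond in the isopropenyl position.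

Step 3
Reactants: 7 (S)-4-benzyl-3-[(2S)-5-methyl-2-(prop-1-en-2-yl)hex-4-enoyl]oxazolidin-2-one
Product: 8 (S)-lavandulol [(2S)-5-methyl-2-(prop-1-en-2-yl)hex-4-en-1-ol]
Conditions: LiBH4, MeOH (1 equiv), Et2O, 0 °C
Reagents that add atoms: none
Why: Hydride reduction of the exocyclic imide carbonyl (reductive removal of the Evans auxiliary) is non-basic, so the α-centre next to the isopropenyl group should be neither epimerised nor drawn back into conjugation.

Step 4
Reactants: 8 (S)-lavandulol
Product: 9 (3S)-3-(iodomethyl)-2,6-dimethylhepta-1,5-diene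
Conditions: I2, PPh3, imidazole, CH2Cl2, 0 °C → rt
Reagents that add atoms: iodine, II
Why: Appel-type iodination (Garegg–Samuelsson conditions) replaces the primary hydroxyl by SN2 displacement of an oxyphosphonium ion without touching the adjacent stereocentre or the alkenes.

Step 5
Reactants: 10 resorcinol
Product: 11 1,3-bis(methoxymethoxy)benzene
Conditions: MOMCl, iPr2NEt, CH2Cl2, 0 °C → rt
Reagents that add atoms: chloromethyl methyl ether, COCCl
Why: O-alkylation of both phenols with the reactive chloromethyl ether (MOM protection) installs the acetal groups that later direct both metalations.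

Step 6
Reactants: 11 1,3-bis(methoxymethoxy)benzene
Product: 13 2-iodo-1,3-bis(methoxymethoxy)benzene, via 2-lithio arene 12 (not isolated)
Conditions: n-BuLi, THF, 0 °C; then I2, −78 °C → rt
Reagents that add atoms: iodine, II
Why: Directed ortho-metalation takes place at C2 between the two cooperating MOM-oxy groups, and the aryllithium is trapped by iodine.

Step 7
Reactants: 9 (3S)-3-(iodomethyl)-2,6-dimethylhepta-1,5-diene; 13 2-iodo-1,3-bis(methoxymethoxy)benzene
Product: 15 1,3-bis(methoxymethoxy)-2-[(2R)-5-methyl-2-(prop-1-en-2-yl)hex-4-en-1-yl]benzene, via lavandulylzinc iodide 14 (not isolated)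
Conditions: Zn dust, LiCl, THF, 40 °C; then 13, Pd(OAc)2 (2 mol %), SPhos (4 mol %), THF, 50 °C
Reagents that add atoms: none
Why: Negishi coupling: LiCl-assisted zinc insertion into the primary iodide gives an alkylzinc whose stereocentre lies β to the metal and is not involved, and a zerovalent palladium/SPhos catalyst should couple it with the hindered aryl iodide faster than β-hydride elimination.

Step 8
Reactants: 15 1,3-bis(methoxymethoxy)-2-[(R)-lavandulyl]benzene
Product: 17 2,4-bis(methoxymethoxy)-3-[(R)-lavandulyl]benzaldehyde, via 4-lithio arene 16 (not isolated)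
Conditions: n-BuLi, TMEDA, THF, 0 °C; then DMF, 0 °C → rt; H2O
Reagents that add atoms: N,N-dimethylformamide, CN(C)C=O
Why: Directed ortho-metalation next to a MOM-oxy group (the two open positions are equivalent) followed by formylation with DMF gives the aldehyde, the allylic and benzylic C–H bonds not being competitive under these kinetic conditions.

Step 9
Reactants: 17 2,4-bis(methoxymethoxy)-3-[(R)-lavandulyl]benzaldehyde
Product: 18 2-hydroxy-4-(methoxymethoxy)-3-[(R)-lavandulyl]benzaldehyde
Conditions: MgBr2·OEt2, Et2O/CH2Cl2, 0 °C → rt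
Reagents that add atoms: none
Why: Chelation-controlled Lewis acid cleavage of an acetal: magnesium binds between the formyl oxygen and the neighbouring MOM-oxy group, so bromide opens only that acetal, while the distal MOM ether and the alkenes should survive the aprotic conditions.

Step 10
Reactants: 18 2-hydroxy-4-(methoxymethoxy)-3-[(R)-lavandulyl]benzaldehyde
Product: 19 2-(hydroxymethyl)-5-(methoxymethoxy)-6-[(R)-lavandulyl]phenol
Conditions: NaBH4, MeOH/THF, 0 °C
Reagents that add atoms: none
Why: Borohydride reduction of the aldehyde gives the salicyl alcohol under conditions that touch neither the MOM ether nor the alkenes.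

Step 11
Reactants: 19 2-(hydroxymethyl)-5-(methoxymethoxy)-6-[(R)-lavandulyl]phenol
Product: 20 2-{[(tert-butyldimethylsilyl)oxy]methyl}-5-(methoxymethoxy)-6-[(R)-lavandulyl]phenol
Conditions: TBSCl (1.05 equiv), imidazole, CH2Cl2, 0 °C
Reagents that add atoms: tert-butyldimethylsilyl chloride, CC(C)(C)[Si](C)(C)Cl
Why: Silylation should be selective for the unhindered primary hydroxyl, because the phenol is flanked by two ortho substituents and reacts much more slowly with the bulky silyl chloride.

Step 12
Reactants: 21 4-hydroxy-2-methoxybenzoic acid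
Product: 23 2-methoxy-4-(methoxymethoxy)benzoic acid, via methoxymethyl ester 22 (not isolated)
Conditions: MOMCl (2.5 equiv), iPr2NEt, CH2Cl2, 0 °C → rt; then LiOH, THF/MeOH/H2O, rt; 1 M HCl to pH 4, 0 °C
Reagents that add atoms: chloromethyl methyl ether, COCCl; lithium hydroxide, [Li+].[OH-]
Why: Exhaustive MOM alkylation of phenol and carboxylic acid followed by saponification of the labile MOM ester (acyl substitution by hydroxide) frees the acid and keeps the aryl MOM ether.

Step 13
Reactants: 20 2-{[(tert-butyldimethylsilyl)oxy]methyl}-5-(methoxymethoxy)-6-[(R)-lavandulyl]phenol; 23 2-methoxy-4-(methoxymethoxy)benzoic acid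
Product: 24 2-{[(tert-butyldimethylsilyl)oxy]methyl}-5-(methoxymethoxy)-6-[(R)-lavandulyl]phenyl 2-methoxy-4-(methoxymethoxy)benzoate
Conditions: EDC·HCl, DMAP, CH2Cl2, rt
Reagents that add atoms: none
Why: Steglich esterification (carbodiimide activation, acyl transfer through the N-acylpyridinium ion) acylates the hindered phenol under neutral conditions that preserve the silyl and MOM ethers.

Step 14
Reactants: 24 the aryl benzoate from step 13
Product: 25 tert-butyl{[4-(methoxymethoxy)-2-({1-[2-methoxy-4-(methoxymethoxy)phenyl]ethenyl}oxy)-3-[(R)-lavandulyl]phenyl]methoxy}dimethylsilane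
Conditions: Cp2TiMe2 (3 equiv), toluene, 70 °C, dark; filtration through basic alumina
Reagents that add atoms: dimethyltitanocene Cp2TiMe2, C[Ti](C)(C1C=CC=C1)C1C=CC=C1
Why: Petasis methylenation: thermolysis of Cp2TiMe2 gives the titanium methylidene, which adds [2+2] to the ester carbonyl and cycloreverts to the 1-aryl-1-aryloxyethene, a transformation established for aryl esters, and the non-acidic medium keeps the enol ether intact.

Step 15
Reactants: 25 the silyl-protected enol ether from step 14
Product: 26 [4-(methoxymethoxy)-2-({1-[2-methoxy-4-(methoxymethoxy)phenyl]ethenyl}oxy)-3-[(R)-lavandulyl]phenyl]methanol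
Conditions: Bu4NF, THF, 0 °C
Reagents that add atoms: none
Why: Fluoride-induced desilylation frees the benzylic alcohol under basic conditions that the enol ether and the MOM ethers tolerate.

Step 16
Reactants: 26 the benzylic alcohol from step 15
Product: 27 4-(methoxymethoxy)-2-({1-[2-methoxy-4-(methoxymethoxy)phenyl]ethenyl}oxy)-3-[(R)-lavandulyl]benzaldehyde
Conditions: MnO2 (activated, excess), CH2Cl2, rt
Reagents that add atoms: none
Why: Heterogeneous MnO2 oxidation is selective for the benzylic alcohol and, being neutral, should leave the acid-labile enol ether, the MOM ethers and the alkenes alone.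

Step 17
Reactants: 27 4-(methoxymethoxy)-2-({1-[2-methoxy-4-(methoxymethoxy)phenyl]ethenyl}oxy)-3-[(R)-lavandulyl]benzaldehyde
Product: 28 (2S)-7-(methoxymethoxy)-2-[2-methoxy-4-(methoxymethoxy)phenyl]-8-[(R)-lavandulyl]chroman-4-one (7,4'-bis-O-MOM alopecurone G)
Conditions: [Rh(cod)Cl]2 (2.5 mol %), DTBM-SEGPHOS (5.5 mol %; the antipode that gives the 2S product), AgBF4 (5 mol %), THF (degassed), 60 °C
Reagents that add atoms: none
Why: Proposed new method: cationic monovalent rhodium should insert into the formyl C–H of 27 to give a trivalent acyl rhodium hydride held by the enol ether, the alkene then inserts into Rh–H with hydride going to the internal oxygen- and aryl-bearing carbon (C2) and rhodium to the terminal CH2 (C3), and reductive elimination from the seven-membered acyl–alkyl rhodacycle forms C3–C4. The closest known reaction type is the enantioselective intramolecular rhodium hydroacylation of 1,1-disubstituted alkenes held ortho to a benzaldehyde, which gives benzo-fused six-membered ketones; an enol ether as the alkene partner has not been shown. Ring C closes in the 6-endo mode. The C2 stereocentre is set under catalyst control: the chiral bisphosphine selects the enantiotopic face of the enol ether for hydride delivery, and the lavandulyl centre is too remote to interfere. The step needs regioselectivity for the chromanone over the five-membered 2-methylbenzofuranone and must outrun decarbonylation; the 1,1-disubstitution (rhodium avoids the tertiary carbon and a reductive elimination that would build a quaternary centre), the polarisation of the enol ether (hydride to its electrophilic α-carbon) and chelation through the ortho oxygen–alkene unit should secure both. The neutral, aprotic conditions should keep the MOM groups, the remaining enol ether and the base-labile C2 centre intact.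

Step 18
Reactants: 28 7,4'-bis-O-MOM alopecurone G
Product: 29 alopecurone G [(2S)-7-hydroxy-2-(4-hydroxy-2-methoxyphenyl)-8-[(2R)-5-methyl-2-(prop-1-en-2-yl)hex-4-en-1-yl]chroman-4-one]
Conditions: 3 M HCl (aq)/MeOH, rt → 40 °C
Reagents that add atoms: none
Why: Acid-catalysed acetal methanolysis removes both MOM groups as dimethoxymethane, and the mild temperature is chosen to avoid acid-induced cyclisation of the 7-hydroxyl onto the isopropenyl group and ring-opening epimerisation at C2.

**Compound list**

1 | (S)-4-benzyloxazolidin-2-one | O=C1N[C@@H](Cc2ccccc2)CO1 | starting material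
2 | 3-methylbut-2-enoyl chloride | CC(C)=CC(=O)Cl | starting material
3 | N-lithio (S)-4-benzyloxazolidin-2-one | O=C1OC[C@H](Cc2ccccc2)N1[Li] | intermediate
4 | (S)-4-benzyl-3-(3-methylbut-2-enoyl)oxazolidin-2-one | CC(C)=CC(=O)N1C(=O)OC[C@@H]1Cc1ccccc1 | intermediate
5 | prenyl bromide (1-bromo-3-methylbut-2-ene) | CC(C)=CCBr | starting material
6 | sodium (Z)-dienolate of 4 | C=C(C)/C=C(\O[Na])N1C(=O)OC[C@@H]1Cc1ccccc1 | intermediate
7 | (S)-4-benzyl-3-[(2S)-5-methyl-2-(prop-1-en-2-yl)hex-4-enoyl]oxazolidin-2-one | C=C(C)[C@H](CC=C(C)C)C(=O)N1C(=O)OC[C@@H]1Cc1ccccc1 | intermediate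
8 | (S)-lavandulol, (2S)-5-methyl-2-(prop-1-en-2-yl)hex-4-en-1-ol | C=C(C)[C@H](CC=C(C)C)CO | intermediate
9 | (3S)-3-(iodomethyl)-2,6-dimethylhepta-1,5-diene | C=C(C)[C@H](CC=C(C)C)CI | intermediate
10 | resorcinol | Oc1cccc(O)c1 | starting material
11 | 1,3-bis(methoxymethoxy)benzene | COCOc1cccc(OCOC)c1 | intermediate
12 | 2-lithio-1,3-bis(methoxymethoxy)benzene | COCOc1cccc(OCOC)c1[Li] | intermediate
13 | 2-iodo-1,3-bis(methoxymethoxy)benzene | COCOc1cccc(OCOC)c1I | intermediate
14 | [(2S)-5-methyl-2-(prop-1-en-2-yl)hex-4-en-1-yl]zinc iodide | C=C(C)[C@H](CC=C(C)C)C[Zn]I | intermediate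
15 | 1,3-bis(methoxymethoxy)-2-[(2R)-5-methyl-2-(prop-1-en-2-yl)hex-4-en-1-yl]benzene | C=C(C)[C@H](CC=C(C)C)Cc1c(OCOC)cccc1OCOC | intermediate
16 | 4-lithio derivative of 15 | C=C(C)[C@H](CC=C(C)C)Cc1c(OCOC)ccc([Li])c1OCOC | intermediate
17 | 2,4-bis(methoxymethoxy)-3-[(R)-lavandulyl]benzaldehyde | C=C(C)[C@H](CC=C(C)C)Cc1c(OCOC)ccc(C=O)c1OCOC | intermediate
18 | 2-hydroxy-4-(methoxymethoxy)-3-[(R)-lavandulyl]benzaldehyde | C=C(C)[C@H](CC=C(C)C)Cc1c(OCOC)ccc(C=O)c1O | intermediate
19 | 2-(hydroxymethyl)-5-(methoxymethoxy)-6-[(R)-lavandulyl]phenol | C=C(C)[C@H](CC=C(C)C)Cc1c(OCOC)ccc(CO)c1O | intermediate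
20 | 2-{[(tert-butyldimethylsilyl)oxy]methyl}-5-(methoxymethoxy)-6-[(R)-lavandulyl]phenol | C=C(C)[C@H](CC=C(C)C)Cc1c(OCOC)ccc(CO[Si](C)(C)C(C)(C)C)c1O | intermediate
21 | 4-hydroxy-2-methoxybenzoic acid | COc1cc(O)ccc1C(=O)O | starting material
22 | methoxymethyl 2-methoxy-4-(methoxymethoxy)benzoate | COCOC(=O)c1ccc(OCOC)cc1OC | intermediate
23 | 2-methoxy-4-(methoxymethoxy)benzoic acid | COCOc1ccc(C(=O)O)c(OC)c1 | intermediate
24 | 2-{[(tert-butyldimethylsilyl)oxy]methyl}-5-(methoxymethoxy)-6-[(R)-lavandulyl]phenyl 2-methoxy-4-(methoxymethoxy)benzoate | C=C(C)[C@H](CC=C(C)C)Cc1c(OCOC)ccc(CO[Si](C)(C)C(C)(C)C)c1OC(=O)c1ccc(OCOC)cc1OC | intermediate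
25 | tert-butyl{[4-(methoxymethoxy)-2-({1-[2-methoxy-4-(methoxymethoxy)phenyl]ethenyl}oxy)-3-[(R)-lavandulyl]phenyl]methoxy}dimethylsilane | C=C(C)[C@H](CC=C(C)C)Cc1c(OCOC)ccc(CO[Si](C)(C)C(C)(C)C)c1OC(=C)c1ccc(OCOC)cc1OC | intermediate
26 | [4-(methoxymethoxy)-2-({1-[2-methoxy-4-(methoxymethoxy)phenyl]ethenyl}oxy)-3-[(R)-lavandulyl]phenyl]methanol | C=C(C)[C@H](CC=C(C)C)Cc1c(OCOC)ccc(CO)c1OC(=C)c1ccc(OCOC)cc1OC | intermediate
27 | 4-(methoxymethoxy)-2-({1-[2-methoxy-4-(methoxymethoxy)phenyl]ethenyl}oxy)-3-[(R)-lavandulyl]benzaldehyde | C=C(C)[C@H](CC=C(C)C)Cc1c(OCOC)ccc(C=O)c1OC(=C)c1ccc(OCOC)cc1OC | intermediate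
28 | (2S)-7-(methoxymethoxy)-2-[2-methoxy-4-(methoxymethoxy)phenyl]-8-[(R)-lavandulyl]chroman-4-one | C=C(C)[C@H](CC=C(C)C)Cc1c(OCOC)ccc2c1O[C@H](c1ccc(OCOC)cc1OC)CC2=O | intermediate
29 | alopecurone G | C=C(C)[C@H](CC=C(C)C)Cc1c(O)ccc2c1O[C@H](c1ccc(O)cc1OC)CC2=O | target

**Step count**

Total: 18 steps. Longest linear sequence: 15 steps (steps 1–4, 7–11, 13–18).

**Steps most likely to fail, with fallbacks**

1. Step 17 (hydroacylation). The risks are hydride transfer in the reverse sense, so that the five-membered ketone forms, decarbonylation of the acyl rhodium hydride, and weak facial discrimination at C2. The fallback uses known chemistry, sets out from 15 and returns at 28.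
   - Arene 15 would be lithiated as in step 8 (aryllithium 16) and acylated with N-methoxy-N-methylacetamide to give 1-{2,4-bis(methoxymethoxy)-3-[(R)-lavandulyl]phenyl}ethan-1-one F1.
   - Chelation-controlled removal of the ortho MOM group (MgBr2·OEt2, as in step 9) would give 1-{2-hydroxy-4-(methoxymethoxy)-3-[(R)-lavandulyl]phenyl}ethan-1-one F2.
   - Heating with N,N-dimethylformamide dimethyl acetal would give (E)-3-(dimethylamino)-1-{2-hydroxy-4-(methoxymethoxy)-3-[(R)-lavandulyl]phenyl}prop-2-en-1-one F3, which should close on silica gel or with catalytic pyridinium tosylate to 7-(methoxymethoxy)-8-[(R)-lavandulyl]-4H-chromen-4-one F4.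
   - The ring B partner would come from commercial 4-bromo-3-methoxyphenol: MOM protection gives 1-bromo-2-methoxy-4-(methoxymethoxy)benzene F5, and palladium-catalysed borylation with B2(OH)4 and KOAc gives [2-methoxy-4-(methoxymethoxy)phenyl]boronic acid F6.
   - Rhodium-catalysed asymmetric conjugate addition of F6 to F4 ([RhCl(C2H4)2]2, chiral diene ligand of the antipode that gives 2S, aq. KOH, toluene) would then give 28, and step 18 follows unchanged.

2. Step 14 (methylenation). The risks are slow methylenation of the doubly ortho-flanked, electron-rich aryl ester, so that Cp2TiMe2 decomposes before conversion is complete, and hydrolytic loss of the enol ether during isolation. The fallback forms the enol ether C–O bond instead of the C=CH2 bond; it sets out from 20 and returns at 25.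
   - Commercial 1-(4-hydroxy-2-methoxyphenyl)ethan-1-one would be MOM-protected to give 1-[2-methoxy-4-(methoxymethoxy)phenyl]ethan-1-one F7.
   - Deprotonation with KN(SiMe3)2 would give potassium 1-[2-methoxy-4-(methoxymethoxy)phenyl]ethen-1-olate F8, which N-phenylbis(trifluoromethanesulfonimide) would trap as 1-[2-methoxy-4-(methoxymethoxy)phenyl]ethenyl trifluoromethanesulfonate F9.
   - Palladium-catalysed C–O coupling of phenol 20 with F9 (Pd2(dba)3, 2-(di-tert-butylphosphino)biphenyl, K3PO4, toluene, 80 °C) would give 25 directly, and steps 15–18 follow.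

3. Step 7 (Negishi coupling). The risks are β-hydride elimination from the alkylpalladium intermediate outpacing reductive elimination at the di-ortho-alkoxy aryl centre, and sluggish zinc insertion. The fallback replaces the cross-coupling by a polar substitution; it sets out from 11 and 9 and returns at 15.
   - Aryllithium 12, generated from 11 as in step 6, would be alkylated directly with iodide 9 in THF/DMPU at −78 → 0 °C (SN2 at the primary carbon).
   - This would give 15 without palladium or zinc and would make step 6 unnecessary; no new compound arises on this path (entry F0).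

**Further compounds**

F1 | step 17 | 1-{2,4-bis(methoxymethoxy)-3-[(2R)-5-methyl-2-(prop-1-en-2-yl)hex-4-en-1-yl]phenyl}ethan-1-one | C=C(C)[C@H](CC=C(C)C)Cc1c(OCOC)ccc(C(C)=O)c1OCOC
F2 | step 17 | 1-{2-hydroxy-4-(methoxymethoxy)-3-[(2R)-5-methyl-2-(prop-1-en-2-yl)hex-4-en-1-yl]phenyl}ethan-1-one | C=C(C)[C@H](CC=C(C)C)Cc1c(OCOC)ccc(C(C)=O)c1O
F3 | step 17 | (E)-3-(dimethylamino)-1-{2-hydroxy-4-(methoxymethoxy)-3-[(2R)-5-methyl-2-(prop-1-en-2-yl)hex-4-en-1-yl]phenyl}prop-2-en-1-one | C=C(C)[C@H](CC=C(C)C)Cc1c(OCOC)ccc(C(=O)/C=C/N(C)C)c1O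
F4 | step 17 | 7-(methoxymethoxy)-8-[(2R)-5-methyl-2-(prop-1-en-2-yl)hex-4-en-1-yl]-4H-chromen-4-one | C=C(C)[C@H](CC=C(C)C)Cc1c(OCOC)ccc2c1OC=CC2=O
F5 | step 17 | 1-bromo-2-methoxy-4-(methoxymethoxy)benzene | COCOc1ccc(Br)c(OC)c1
F6 | step 17 | [2-methoxy-4-(methoxymethoxy)phenyl]boronic acid | COCOc1ccc(B(O)O)c(OC)c1
F7 | step 14 | 1-[2-methoxy-4-(methoxymethoxy)phenyl]ethan-1-one | COCOc1ccc(C(C)=O)c(OC)c1
F8 | step 14 | potassium 1-[2-methoxy-4-(methoxymethoxy)phenyl]ethen-1-olate | C=C(O[K])c1ccc(OCOC)cc1OC
F9 | step 14 | 1-[2-methoxy-4-(methoxymethoxy)phenyl]ethenyl trifluoromethanesulfonate | C=C(OS(=O)(=O)C(F)(F)F)c1ccc(OCOC)cc1OC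
F0 | step 7 | none | none
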